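**Plan**

- Retrosynthesis: after O–Si cleavage, the phenol ring is cut at C1–C2 and C5–C6 (C1 = C–O carbon, C6 = carbon bearing the bicycle). This is possible because ring carbons C2(Br)–C3(CH3)–C4(Br)–C5(H) are C3–C6 of a 3,5-dibromo-4-methyl-2-pyrone, C1 and C6 are the two carbons of a silyl ynol ether, and the pyrone O1–C2 unit leaves as CO2.
- The ynol ether is cut back at O–C(sp), at the alkyne carbon (aldehyde homologation), at the cyclopropane methylene and at the two methyl groups, to methyl 2-oxocyclopentanecarboxylate. The pyrone is cut back to ethyl 3-methylbut-2-enoate, a formyl carbon and two bromines.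
- Forward: the five-membered ring is bought, the cyclopropane ring of the bicyclo[3.1.0]hexane is closed on it, and the pyrone ring is made separately. The benzene ring is formed last by Diels–Alder reaction with loss of CO2, then the silyl group is removed.
- Stereochemistry: the quaternary C2 of the bicycle comes from auxiliary-controlled methylation of the keto ester as its L-valine tert-butyl ester enamine. C1 and C5 come from a hydroxyl-directed Simmons–Smith reaction relayed from C2. No later step creates or endangers a stereocentre.

Key step: step 12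

Assumption: methylation of the lithiated L-valine tert-butyl ester enamine in toluene with one equivalent of HMPA is taken to give the (R)-keto ester. The facial sense of this alkylation depends on the lithium ligand (HMPA against THF or dioxolane), so the ligand, or failing that the D-valine ester, is chosen to give the (R)-product, with no change downstream. The valine ester is used as the free base liberated from its commercial hydrochloride.

**Route**

Step 1
Reactants: 1 methyl 2-oxocyclopentane-1-carboxylate; 2 tert-butyl L-valinate
Product: 3 methyl 2-{[(2S)-1-tert-butoxy-3-methyl-1-oxobutan-2-yl]amino}cyclopent-1-ene-1-carboxylate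
Conditions: BF3·OEt2 (cat.), PhMe, reflux, Dean–Stark
Reagents that add atoms: none
Why: Acid-catalysed condensation of a primary amine with a β-keto ester (enamine formation) is driven by azeotropic removal of water and stops at the hydrogen-bonded vinylogous carbamate, the valine stereocentre being untouched.

Step 2
Reactants: 3 methyl 2-{[(2S)-1-tert-butoxy-3-methyl-1-oxobutan-2-yl]amino}cyclopent-1-ene-1-carboxylate
Product: 6 methyl (1R)-1-methyl-2-oxocyclopentane-1-carboxylate, via lithio-enamine 4 (not isolated), via methylated imine 5 (not isolated)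
Conditions: LiN(i-Pr)2, PhMe, −78 °C; HMPA (1 equiv); MeI, −78 → −40 °C; then 1 M aq. HCl, rt
Reagents that add atoms: iodomethane, CI; water, O
Why: Auxiliary-controlled alkylation of a chelated lithio-enamine: lithium is held by the nitrogen and the ester carbonyls so that the isopropyl group of the valine unit and the lithium ligand leave one face of the α-carbon open to MeI, which sets the quaternary centre as R, after which mild aqueous acid hydrolyses the imine to the ketone and returns the auxiliary.

Step 3
Reactants: 6 methyl (1R)-1-methyl-2-oxocyclopentane-1-carboxylate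
Product: 8 methyl (1R)-1-methyl-2-[(trifluoromethanesulfonyl)oxy]cyclopent-2-ene-1-carboxylate, via potassium enolate 7 (not isolated)
Conditions: KN(SiMe3)2, THF, −78 °C; then PhNTf2, −78 °C → rt
Reagents that add atoms: N-phenylbis(trifluoromethanesulfonimide), O=S(=O)(N(c1ccccc1)S(=O)(=O)C(F)(F)F)C(F)(F)F
Why: The ketone can enolise only towards C3 because C1 is quaternary, so the amide base gives one enolate that PhNTf2 triflates on oxygen (enol triflate formation) without risk to the stereocentre, which bears no hydrogen.

Step 4
Reactants: 8 methyl (1R)-1-methyl-2-[(trifluoromethanesulfonyl)oxy]cyclopent-2-ene-1-carboxylate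
Product: 9 methyl (1R)-1,2-dimethylcyclopent-2-ene-1-carboxylate
Conditions: MeMgBr, Fe(acac)3 (5 mol %), THF/NMP, −30 → 0 °C
Reagents that add atoms: methylmagnesium bromide, C[Mg]Br
Why: Iron-catalysed Kumada-type cross-coupling of alkenyl triflates with MeMgBr proceeds at low temperature, where the hindered α-quaternary methyl ester is not attacked by the Grignard reagent.

Step 5
Reactants: 9 methyl (1R)-1,2-dimethylcyclopent-2-ene-1-carboxylate
Product: 10 [(1R)-1,2-dimethylcyclopent-2-en-1-yl]methanol
Conditions: LiAlH4, Et2O, 0 °C → rt; then H2O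
Reagents that add atoms: none
Why: LiAlH4 reduces the ester to the primary alcohol (hydride reduction) and leaves the isolated trisubstituted alkene and the quaternary centre alone.

Step 6
Reactants: 10 [(1R)-1,2-dimethylcyclopent-2-en-1-yl]methanol
Product: 11 [(1S,2R,5R)-1,2-dimethylbicyclo[3.1.0]hexan-2-yl]methanol
Conditions: Et2Zn, CH2I2, CH2Cl2, 0 °C → rt
Reagents that add atoms: diiodomethane, ICI
Why: In this Simmons–Smith cyclopropanation (Furukawa variant) the zinc alkoxide of the homoallylic alcohol binds the zinc carbenoid and delivers the methylene to the alkene face on the side of the CH2OH group, which sets C1 (S) and C5 (R) with the cyclopropane methylene syn to the hydroxymethyl group, the group whose carbon ends as the arene carbon.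

Step 7
Reactants: 11 [(1S,2R,5R)-1,2-dimethylbicyclo[3.1.0]hexan-2-yl]methanol
Product: 12 (1S,2R,5R)-1,2-dimethylbicyclo[3.1.0]hexane-2-carbaldehyde
Conditions: Dess–Martin periodinane, CH2Cl2, 0 °C → rt
Reagents that add atoms: none
Why: Dess–Martin oxidation converts the neopentyl-type primary alcohol into the aldehyde under near-neutral conditions, and the product, having no α-hydrogen, can neither enolise nor epimerise.

Step 8
Reactants: 12 (1S,2R,5R)-1,2-dimethylbicyclo[3.1.0]hexane-2-carbaldehyde
Product: 13 (1S,2S,5R)-2-ethynyl-1,2-dimethylbicyclo[3.1.0]hexane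
Conditions: MeC(O)C(N2)P(O)(OMe)2, K2CO3, MeOH, 0 °C → rt
Reagents that add atoms: dimethyl (1-diazo-2-oxopropyl)phosphonate, COP(=O)(OC)C(=[N+]=[N-])C(C)=O
Why: Seyferth–Gilbert homologation in the Ohira–Bestmann variant turns a non-enolisable aldehyde into the terminal alkyne in basic methanol and adds the one carbon that becomes the C–O carbon of the phenol, the volatile product being carried on as a dried solution (the change of the C2 descriptor to S is only a change of substituent priority).

Step 9
Reactants: 13 (1S,2S,5R)-2-ethynyl-1,2-dimethylbicyclo[3.1.0]hexane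
Product: 16 ({[(1S,2R,5R)-1,2-dimethylbicyclo[3.1.0]hexan-2-yl]ethynyl}oxy)triisopropylsilane, via lithium acetylide 14 (not isolated), via lithium ynolate 15 (not isolated)
Conditions: n-BuLi, THF, −78 °C; then t-BuOOH/LiN(SiMe3)2 (premixed), THF, −78 → 0 °C; then i-Pr3SiOTf, −78 °C; chromatography on Et3N-deactivated SiO2
Reagents that add atoms: tert-butyl hydroperoxide, CC(C)(C)OO; triisopropylsilyl trifluoromethanesulfonate, CC(C)[Si](C(C)C)(C(C)C)OS(=O)(=O)C(F)(F)F
Why: A lithium acetylide attacks the electrophilic oxygen of lithium tert-butyl peroxide to give the ynolate (acetylide oxidation), which the bulky silyl triflate traps on oxygen to give the isolable triisopropylsilyl ynol ether, all bond changes being at the alkyne terminus remote from the quaternary carbon.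

Step 10
Reactants: 17 ethyl 3-methylbut-2-enoate
Product: 19 4-methyl-2H-pyran-2-one, via hydroxydienoate 18 (not isolated)
Conditions: HCO2Et, t-BuOK, THF, 0 °C → rt; then AcOH, H2SO4 (cat.), 90 °C
Reagents that add atoms: ethyl formate, CCOC=O
Why: Under reversible alkoxide conditions the vinylogous Claisen condensation with ethyl formate should settle on the conjugated γ-formyl enolate, and hot acid then equilibrates the C2–C3 double bond and lets the enol oxygen displace ethanol from the ester (lactonisation) to give the 2-pyrone.

Step 11
Reactants: 19 4-methyl-2H-pyran-2-one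
Product: 21 3,5-dibromo-4-methyl-2H-pyran-2-one, via monobromopyrone 20 (not isolated)
Conditions: Br2 (2.2 equiv), NaOAc, AcOH, rt → 60 °C, dark
Reagents that add atoms: bromine, BrBr
Why: C3 and C5 are the nucleophilic positions of a 2-pyrone and both are activated by the 4-methyl group, so ionic bromination in buffered acetic acid in the dark (electrophilic substitution by addition–elimination) should brominate C3 and then C5 and leave C6 and the methyl group untouched.

Step 12
Reactants: 16 ({[(1S,2R,5R)-1,2-dimethylbicyclo[3.1.0]hexan-2-yl]ethynyl}oxy)triisopropylsilane; 21 3,5-dibromo-4-methyl-2H-pyran-2-one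
Product: 23 {2,4-dibromo-6-[(1S,2R,5R)-1,2-dimethylbicyclo[3.1.0]hexan-2-yl]-3-methylphenoxy}triisopropylsilane, via bridged lactone 22 (not isolated)
Conditions: PhMe, 100 °C, sealed tube, 2,6-di-tert-butyl-4-methylpyridine (cat.)
Reagents that add atoms: none
Why: The electron-rich siloxyalkyne 16 and the electron-poor dibromopyrone 21 should combine in a polarised, asynchronous [4+2] cycloaddition in which the nucleophilic alkyne carbon remote from oxygen bonds to the electrophilic C6–H of the pyrone and the silyloxy-bearing carbon bonds to C3–Br, giving the 2-oxabicyclo[2.2.2]octadienone 22, which loses CO2 by retro-[4+2] at the reaction temperature. The closest known reaction type is the Diels–Alder/decarboxylation benzannulation of 2-pyrones, 3,5-dibromo-2-pyrones included, with ynamines, alkoxyalkynes and siloxyalkynes. The benzene ring is thus closed by an intermolecular cycloaddition that makes the C1–C2 and C5–C6 bonds of the phenol in one operation, the other four ring carbons arriving intact from the pyrone with both bromines and the methyl group in place. No stereocentre is created, because the two bridgehead centres of 22 vanish on aromatisation, and the three centres of the bicyclo[3.1.0]hexane are remote from the reacting carbons and are not touched under neutral thermal conditions that also spare the cyclopropane. The step needs regioselectivity, which the matched polarisation (ynol ether β-carbon to pyrone C6) and sterics (the quaternary substituent next to C–H and not next to C–Br) both secure; the triisopropylsilyl group and the moderate temperature guard against silyl migration to a silylketene.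

Step 13
Reactants: 23 {2,4-dibromo-6-[(1S,2R,5R)-1,2-dimethylbicyclo[3.1.0]hexan-2-yl]-3-methylphenoxy}triisopropylsilane
Product: 24 2,4-dibromo-6-[(1S,2R,5R)-1,2-dimethylbicyclo[3.1.0]hexan-2-yl]-3-methylphenol
Conditions: Bu4NF, THF, 0 °C; then aq. NH4Cl
Reagents that add atoms: none
Why: Fluoride attacks silicon and releases the hindered phenoxide (fluoride-mediated desilylation), conditions that are neither strongly acidic nor electrophilic and so leave the aryl cyclopropane and both C–Br bonds intact.

**Compound list**

1 | methyl 2-oxocyclopentane-1-carboxylate | COC(=O)C1CCCC1=O | starting material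
2 | tert-butyl L-valinate, (S), free base | CC(C)[C@H](N)C(=O)OC(C)(C)C | starting material
3 | methyl 2-{[(2S)-1-tert-butoxy-3-methyl-1-oxobutan-2-yl]amino}cyclopent-1-ene-1-carboxylate | COC(=O)C1=C(N[C@@H](C(C)C)C(=O)OC(C)(C)C)CCC1 | intermediate
4 | lithio-enamine, N-lithium salt of 3 (not isolated) | [Li+].COC(=O)C1=C([N-][C@@H](C(C)C)C(=O)OC(C)(C)C)CCC1 | intermediate
5 | methyl (1R)-2-{[(2S)-1-tert-butoxy-3-methyl-1-oxobutan-2-yl]imino}-1-methylcyclopentane-1-carboxylate (not isolated) | COC(=O)[C@]1(C)CCCC1=N[C@@H](C(C)C)C(=O)OC(C)(C)C | intermediate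
6 | methyl (1R)-1-methyl-2-oxocyclopentane-1-carboxylate | COC(=O)[C@]1(C)CCCC1=O | intermediate
7 | potassium (5R)-5-(methoxycarbonyl)-5-methylcyclopent-1-en-1-olate (not isolated) | [K+].COC(=O)[C@]1(C)CCC=C1[O-] | intermediate
8 | methyl (1R)-1-methyl-2-[(trifluoromethanesulfonyl)oxy]cyclopent-2-ene-1-carboxylate | COC(=O)[C@]1(C)CCC=C1OS(=O)(=O)C(F)(F)F | intermediate
9 | methyl (1R)-1,2-dimethylcyclopent-2-ene-1-carboxylate | COC(=O)[C@]1(C)CCC=C1C | intermediate
10 | [(1R)-1,2-dimethylcyclopent-2-en-1-yl]methanol | OC[C@]1(C)CCC=C1C | intermediate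
11 | [(1S,2R,5R)-1,2-dimethylbicyclo[3.1.0]hexan-2-yl]methanol (CH2OH cis to the cyclopropane CH2, the two methyl groups cis) | OC[C@]1(C)CC[C@@H]2C[C@@]21C | intermediate
12 | (1S,2R,5R)-1,2-dimethylbicyclo[3.1.0]hexane-2-carbaldehyde | O=C[C@]1(C)CC[C@@H]2C[C@@]21C | intermediate
13 | (1S,2S,5R)-2-ethynyl-1,2-dimethylbicyclo[3.1.0]hexane | C#C[C@]1(C)CC[C@@H]2C[C@@]21C | intermediate
14 | lithium acetylide of 13 (not isolated) | [Li+].[C-]#C[C@]1(C)CC[C@@H]2C[C@@]21C | intermediate
15 | lithium 2-[(1S,2R,5R)-1,2-dimethylbicyclo[3.1.0]hexan-2-yl]ethyn-1-olate (not isolated) | [Li+].[O-]C#C[C@]1(C)CC[C@@H]2C[C@@]21C | intermediate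
16 | ({[(1S,2R,5R)-1,2-dimethylbicyclo[3.1.0]hexan-2-yl]ethynyl}oxy)triisopropylsilane | CC(C)[Si](C(C)C)(C(C)C)OC#C[C@]1(C)CC[C@@H]2C[C@@]21C | intermediate
17 | ethyl 3-methylbut-2-enoate | CCOC(=O)C=C(C)C | starting material
18 | ethyl 5-hydroxy-3-methylpenta-2,4-dienoate, enol form of the γ-formyl ester, present as its potassium enolate, mixture of double-bond isomers (not isolated) | CCOC(=O)C=C(C)C=CO | intermediate
19 | 4-methyl-2H-pyran-2-one | Cc1ccoc(=O)c1 | intermediate
20 | 3-bromo-4-methyl-2H-pyran-2-one (not isolated) | Cc1ccoc(=O)c1Br | intermediate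
21 | 3,5-dibromo-4-methyl-2H-pyran-2-one | Cc1c(Br)coc(=O)c1Br | intermediate
22 | 4,7-dibromo-6-[(1S,2R,5R)-1,2-dimethylbicyclo[3.1.0]hexan-2-yl]-8-methyl-5-[(triisopropylsilyl)oxy]-2-oxabicyclo[2.2.2]octa-5,7-dien-3-one, either bridgehead configuration (not isolated) | O=C1OC2C(Br)=C(C)C1(Br)C(O[Si](C(C)C)(C(C)C)C(C)C)=C2[C@]3(C)CC[C@@H]4C[C@@]43C | intermediate
23 | {2,4-dibromo-6-[(1S,2R,5R)-1,2-dimethylbicyclo[3.1.0]hexan-2-yl]-3-methylphenoxy}triisopropylsilane | Cc1c(Br)cc([C@]2(C)CC[C@@H]3C[C@@]32C)c(O[Si](C(C)C)(C(C)C)C(C)C)c1Br | intermediate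
24 | 2,4-dibromo-6-[(1S,2R,5R)-1,2-dimethylbicyclo[3.1.0]hexan-2-yl]-3-methylphenol | Cc1c(Br)cc([C@]2(C)CC[C@@H]3C[C@@]32C)c(O)c1Br | target

**Step count**

Total: 13 steps. Longest linear sequence: 11 steps (steps 1–9, 12 and 13) from methyl 2-oxocyclopentane-1-carboxylate; the pyrone branch is 2 steps (steps 10 and 11).

**Steps most likely to fail**

Step 12. The cycloaddition may not take place for steric reasons (a tertiary alkyl group on the alkyne; methyl and bromine flanking the diene). The ynol ether may rearrange by 1,3-silyl shift to a silylketene before it reacts, or a stepwise addition may end in [2+2] closure. A π-acid such as AgNTf2 at ambient temperature is the first change of conditions. The fallback keeps the pyrone and the same two ring bonds but changes the two-carbon partner to a ketene acetal. It sets out from alkyne 13: the ynolate 15 is generated as in step 9 but quenched with dilute aqueous HCl in place of the silyl triflate, which should give 2-[(1S,2S,5R)-1,2-dimethylbicyclo[3.1.0]hexan-2-yl]acetic acid F1. Double deprotonation with LiN(i-Pr)2 and silylation with Me3SiCl should give the bis(trimethylsilyl) ketene acetal F2. Heating F2 with pyrone 21 in toluene is expected to give the bridged lactone F3, which on loss of CO2 gives the cyclohexadiene ketal F4 and on loss of trimethylsilanol the aryl trimethylsilyl ether F5; this is the known course of 2-pyrones with ketene acetals and silyl enol ethers. K2CO3 in methanol removes the silyl group, and the route is rejoined at the target 24.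

Step 9. Oxygen transfer to the acetylide may be incomplete, the remaining acetylide is then silylated on carbon, and the siloxyalkyne may hydrolyse during isolation. The fallback is a Kowalski ester homologation, which reaches the same ynolate from a carbonyl carbon. It sets out from aldehyde 12: Pinnick oxidation (NaClO2, NaH2PO4, 2-methylbut-2-ene, t-BuOH/H2O) should give (1S,2R,5R)-1,2-dimethylbicyclo[3.1.0]hexane-2-carboxylic acid F6, and MeI/K2CO3 in DMF its methyl ester F7. Addition of LiCHBr2 (from CH2Br2 and lithium 2,2,6,6-tetramethylpiperidide, THF, −78 °C), then LiN(SiMe3)2 and n-BuLi, should pass through the dibromomethyl ketone F8 (as its lithium enolate). Bromine–lithium exchange and 1,2-shift then lead to the lithium ynolate 15, which is silylated as in step 9, so the route is rejoined at 16.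

Step 10. Formylation may occur at the α-carbon, the enoate may undergo Michael self-condensation under alkoxide, and the E-configured enol may fail to close the ring. The fallback replaces the Claisen formylation by an aminomethylenation. It sets out from enoate 17: heating with tert-butoxybis(dimethylamino)methane (Bredereck's reagent) should condense at the γ-methyl group to give ethyl 5-(dimethylamino)-3-methylpenta-2,4-dienoate F9. Heating F9 in AcOH with aqueous H2SO4 should hydrolyse the enamine and close the lactone, and the route is rejoined at pyrone 19.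

**Further compounds**

F1 | step 12 | 2-[(1S,2S,5R)-1,2-dimethylbicyclo[3.1.0]hexan-2-yl]acetic acid | OC(=O)C[C@]1(C)CC[C@@H]2C[C@@]21C
F2 | step 12 | ({2-[(1S,2S,5R)-1,2-dimethylbicyclo[3.1.0]hexan-2-yl]ethene-1,1-diyl}bis(oxy))bis(trimethylsilane) | C[Si](C)(C)OC(O[Si](C)(C)C)=C[C@]1(C)CC[C@@H]2C[C@@]21C
F3 | step 12 | 4,7-dibromo-6-[(1S,2S,5R)-1,2-dimethylbicyclo[3.1.0]hexan-2-yl]-8-methyl-5,5-bis[(trimethylsilyl)oxy]-2-oxabicyclo[2.2.2]oct-7-en-3-one | O=C1OC2C(Br)=C(C)C1(Br)C(O[Si](C)(C)C)(O[Si](C)(C)C)C2[C@]3(C)CC[C@@H]4C[C@@]43C
F4 | step 12 | 1,3-dibromo-5-[(1S,2S,5R)-1,2-dimethylbicyclo[3.1.0]hexan-2-yl]-2-methyl-6,6-bis[(trimethylsilyl)oxy]cyclohexa-1,3-diene | C[Si](C)(C)OC1(O[Si](C)(C)C)C(Br)=C(C)C(Br)=CC1[C@]2(C)CC[C@@H]3C[C@@]32C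
F5 | step 12 | {2,4-dibromo-6-[(1S,2R,5R)-1,2-dimethylbicyclo[3.1.0]hexan-2-yl]-3-methylphenoxy}trimethylsilane | Cc1c(Br)cc([C@]2(C)CC[C@@H]3C[C@@]32C)c(O[Si](C)(C)C)c1Br
F6 | step 9 | (1S,2R,5R)-1,2-dimethylbicyclo[3.1.0]hexane-2-carboxylic acid | OC(=O)[C@]1(C)CC[C@@H]2C[C@@]21C
F7 | step 9 | methyl (1S,2R,5R)-1,2-dimethylbicyclo[3.1.0]hexane-2-carboxylate | COC(=O)[C@]1(C)CC[C@@H]2C[C@@]21C
F8 | step 9 | 2,2-dibromo-1-[(1S,2R,5R)-1,2-dimethylbicyclo[3.1.0]hexan-2-yl]ethan-1-one | BrC(Br)C(=O)[C@]1(C)CC[C@@H]2C[C@@]21C
F9 | step 10 | ethyl 5-(dimethylamino)-3-methylpenta-2,4-dienoate | CCOC(=O)C=C(C)C=CN(C)C
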